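## Retrosynthetic overview

1. Numbering used: N4; pyrrolidine N4–C3–C2–C1–C9a; azepanone N4–C5–C6–C7–C8–C9(=O)–C9a; cyclopentene C9a–C10(Et)–C11(O)–C12=C1; fused lactone O–C11, C12–C13(Me)–C14(=O); pendant lactone C18(O)–C19–C20(Me)–C21(=O) on C3.
2. Enabling feature: in the cyclopentene ring the amine-bearing quaternary C9a and the oxygen-bearing C11 flank the C1=C12 double bond. C10–C11(O)–C12=C1–C9a(N4) is therefore a 4-aminocyclopent-2-enol, which at the C11 ketone level is the product of an aza-Piancatelli/Stenhouse-type 4π closure of a 1-amino-4-hydroxypentadienyl cation. C9a, C1, C12 and C11 are then the four carbons of a furan, with C9 as a 2-ester and C10 as the first carbon of a 5-propyl group.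
3. Disconnections: azepanone C8–C9 (Dieckmann, then decarboxylation) ⇐ lactone O–C11 (invertive lactonisation) ⇐ C10–C9a together with N4=C9a, in one operation from a tetrasubstituted furan-2-carboxylate with the amine on the C1 side chain ⇐ C1–C2 (Negishi, serine-derived zinc reagent), C18–C19 (Fukuyama coupling), C12–C13 (furan Johnson–Claisen).
4. Ring order: furan (bought) → pendant lactone → pyrrolidine and cyclopentenone together → fused lactone → azepanone.
5. Stereocontrol: C3 and C20 bought; C18 by CBS reduction; C9a and C10 relayed from C3 in the key step; C11 from C10; C13 by kinetic protonation at the end.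

Key step: step 10

Remark: C13 is formed unselectively in step 2 and is labile in steps 10 and 13, so compounds 9–11, 14–16 and 18–25 are carried as C13 epimer pairs (SMILES left open at that atom); C13 is set in step 13.
Remark: compounds 1, 3, 7, 12 and 17 are taken as commercial; amine 19 is used at once, because as a free base it can transfer an acyl group from the lactone or the furoate to nitrogen.

## Route

Step 1
Reactants: 1 4,5-dibromofuran-2-carbaldehyde
Product: 2 1-(4,5-dibromofuran-2-yl)propan-1-ol (racemic)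
Conditions: EtMgBr, THF, −78 → 0 °C; aq. NH4Cl
Reagents that add atoms: ethylmagnesium bromide CC[Mg]Br
Why: Grignard addition to the aldehyde should be much faster at −78 °C than Br/Mg exchange; the carbinol stereocentre is destroyed in step 2.

Step 2
Reactants: 2 1-(4,5-dibromofuran-2-yl)propan-1-ol; 3 triethyl orthopropionate
Product: 4 ethyl 2-(4,5-dibromo-2-propylfuran-3-yl)propanoate (racemic)
Conditions: EtCO2H (cat.), xylenes, 140 °C, EtOH distilled off
Reagents that add atoms: none
Why: Johnson–Claisen rearrangement of the furfuryl ketene acetal ([3,3] onto the only free ring position next to the carbinol, then rearomatisation) should put the propanoate (C13, C14) on C12 and turn the carbinol carbon into the C10 methylene; the new C13 centre is deliberately uncontrolled.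

Step 3
Reactants: 4 ethyl 2-(4,5-dibromo-2-propylfuran-3-yl)propanoate
Product: 6 methyl 3-bromo-4-(1-ethoxy-1-oxopropan-2-yl)-5-propylfuran-2-carboxylate, via furylmagnesium chloride 5 (not isolated)
Conditions: i-PrMgCl·LiCl, THF, −40 °C; then ClCO2Me, −40 → 0 °C
Reagents that add atoms: methyl chloroformate COC(=O)Cl
Why: halogen–magnesium exchange should occur selectively at the α-bromine (next to the ring oxygen) at a temperature where the ester is untouched, and acylation then installs the C9 ester.

Step 4
Reactants: 6 methyl 3-bromo-4-(1-ethoxy-1-oxopropan-2-yl)-5-propylfuran-2-carboxylate; 7 benzyl (2R)-2-[(tert-butoxycarbonyl)amino]-3-iodopropanoate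
Product: 9 benzyl (2S)-N-Boc-3-(tetrasubstituted furan-3-yl)alaninate, via alkylzinc iodide 8 (not isolated)
Conditions: Zn dust, I2 (cat.), DMF, rt; then 6, Pd2(dba)3 (2.5 mol %), SPhos (5 mol %), DMF, 50 °C
Reagents that add atoms: none
Why: Negishi coupling of the serine-derived β-amino alkylzinc reagent with the ester-activated 3-bromofuran forms C1–C2; the C3 stereocentre is bought (L-serine) and is not touched.

Step 5
Reactants: 9 benzyl (2S)-N-Boc-3-(furan-3-yl)alaninate
Product: 10 (2S)-2-[(tert-butoxycarbonyl)amino]-3-[4-(1-ethoxy-1-oxopropan-2-yl)-2-(methoxycarbonyl)-5-propylfuran-3-yl]propanoic acid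
Conditions: H2 (1 atm), 10% Pd/C, EtOAc, rt
Reagents that add atoms: none
Why: benzyl ester hydrogenolysis frees only the amino-acid carboxyl; the tetrasubstituted furan and the other two esters should survive.

Step 6
Reactants: 10 N-Boc furylalanine
Product: 11 S-ethyl (2S)-2-[(tert-butoxycarbonyl)amino]-3-[4-(1-ethoxy-1-oxopropan-2-yl)-2-(methoxycarbonyl)-5-propylfuran-3-yl]propanethioate
Conditions: EtSH, EDC·HCl, DMAP (cat.), CH2Cl2, 0 °C → rt
Reagents that add atoms: ethanethiol CCS
Why: carbodiimide thioesterification of a carbamate-protected amino acid should proceed without loss of configuration at C3.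

Step 7
Reactants: 11 S-ethyl thioester; 12 methyl (2R)-3-bromo-2-methylpropanoate
Product: 14 methyl (2S,5S)-5-[(tert-butoxycarbonyl)amino]-6-(furan-3-yl)-2-methyl-4-oxohexanoate, via zinc homoenolate 13 (not isolated)
Conditions: Zn dust, I2 (cat.), DMA, 70 °C; then 11, PdCl2(PPh3)2 (10 mol %), toluene, rt
Reagents that add atoms: none
Why: Fukuyama coupling converts the thioester into the C18 ketone chemoselectively (three other esters present) and without epimerising C3; C20 is bought with the zinc reagent, whose stereocentre is not at the metal-bearing carbon.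

Step 8
Reactants: 14 γ-keto ester
Product: 16 tert-butyl N-[(1S)-2-(furan-3-yl)-1-[(2S,4S)-4-methyl-5-oxooxolan-2-yl]ethyl]carbamate, via hydroxy ester 15 (not isolated)
Conditions: (R)-Me-CBS (0.2 equiv), BH3·SMe2, THF, −20 °C; MeOH; then p-TsOH (cat.), toluene, 40 °C
Reagents that add atoms: none
Why: Corey–Bakshi–Shibata reduction should deliver hydride under catalyst control (branched C3 side as the large group) to give the (18S)-alcohol, syn to NHBoc, which is also the sense of non-chelated 1,2-induction; acid-catalysed lactonisation then gives the cis lactone.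

Step 9
Reactants: 16 N-Boc amino lactone; 17 tert-butyl 5-oxopentanoate
Product: 19 tert-butyl 5-{[(1S)-2-(furan-3-yl)-1-[(2S,4S)-4-methyl-5-oxooxolan-2-yl]ethyl]amino}pentanoate, via ammonium trifluoroacetate 18 (not isolated)
Conditions: TFA, CH2Cl2, 0 °C → rt, evaporate; then 17, NaBH(OAc)3, NaOAc (1 equiv), DCE, 0 °C → rt; cold aq. NaHCO3
Reagents that add atoms: none
Why: Boc cleavage followed directly by reductive amination attaches C5–C8 and the future enolate carbon, while the amine stays protonated or is alkylated before it can open the neighbouring lactone.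

Step 10
Reactants: 19 furan secondary amine
Product: 22 bicyclic amino enone (cyclopenta[b]pyrrol-5-one), via enedione ammonium salt 20 (not isolated), via pyrrolinium ion 21 (not isolated)
Conditions: TFA (1.1 equiv), mCPBA (1.05 equiv), CH2Cl2, 0 °C → rt; then NaOAc (3 equiv), MeCN, 4 Å MS, rt → 45 °C
Reagents that add atoms: meta-chloroperoxybenzoic acid OOC(=O)c1cccc(Cl)c1
Why: Proposed new method: mCPBA opens the tetrasubstituted furan of the N-protonated substrate to the (Z)-2-ene-1,4-dione 20; on buffering, the tethered amine adds to the keto-ester carbonyl (5-exo-trig, then loss of water), closing the pyrrolidine as the 1-pyrrolinium ion 21, and enolisation of the butanoyl ketone gives the cation C10=C11(OH)–C12=C1–C9a=N4+, which closes the cyclopentenone by thermal conrotatory 4π-electrocyclisation forming C10–C9a (formally a 5-(enolendo)-exo-trig Mannich closure). The closest known reactions are the ring-closing event of the aza-Piancatelli rearrangement and of Stenhouse salts (furan-derived aminopentadienyl cations giving trans-4-amino-5-substituted cyclopentenones) and acyliminium–enol cyclisations; new here are the generation of the cation from a furan-2-carboxylate by oxidation and condensation with a side-chain alkylamine, and the quaternary C9a. C9a: the pyrrolinium ring fixes N4 outside and the flat ester inside the U-shaped cation, and C10 should bond to the iminium face anti to the C3 lactonyl group (1,3-relay across N4, reinforced by allylic strain with the N-alkyl chain). C10: conrotation of the out-ethyl and out-nitrogen termini places ethyl trans to N4 and cis to the ester; C10 stays epimerisable, so this isomer is also reachable under equilibration. The step needs the amine to choose the keto-ester ketone over the butanoyl ketone, the ester and the lactone (5-ring hemiaminal against 6-ring alternatives), and it needs the two acyl groups cis on the alkene, which the conjugated iminium can regain through its dienamine. That same equilibrium scrambles C13, which is why C13 is set last.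

Step 11
Reactants: 22 bicyclic amino enone
Product: 23 (5R)-allylic alcohol (OH cis to the C10 ethyl group)
Conditions: NaBH4, CeCl3·7H2O, MeOH, −78 °C; AcOH quench at −78 °C
Reagents that add atoms: none
Why: Luche 1,2-reduction; hydride should add to the enone face opposite the C10 ethyl and C9a ester groups, so the C11 hydroxyl ends up cis to ethyl, and the cold acidic quench keeps the γ-hydroxy ester open.

Step 12
Reactants: 23 (5R)-allylic alcohol
Product: 25 tricyclic lactone diester (11S), via allylic mesylate 24 (not isolated)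
Conditions: Ms2O, i-Pr2NEt, CH2Cl2, −20 → 35 °C; aq. NaHCO3
Reagents that add atoms: none
Why: sulfonate activation, then displacement by the carbonyl oxygen of the C13 ethyl ester (neighbouring-group lactonisation, 5-exo-tet) with inversion at C11; SN2 and ion-pair pathways both place the lactone oxygen anti to the C10 ethyl group (the exo ring fusion), and the ethoxy-oxocarbenium ion is hydrolysed on work-up.

Step 13
Reactants: 25 tricyclic lactone diester
Product: 26 tert-butyl ester of the target's 8-carboxylic acid (β-keto ester; C13 set)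
Conditions: LiHMDS (4.5 equiv), THF, −78 → −10 °C; recooled and added to AcOH/THF at −78 °C
Reagents that add atoms: none
Why: Dieckmann condensation of the C8 ester enolate onto the C9a methyl ester closes the azepanone, the only Claisen product that ends as a stable enolate; the inverse acid quench should protonate the C13 dienolate at its α-carbon anti to the C11 ring substituent (and the C20 enolate anti to C18), giving the deconjugated cis-α-methyl lactones.

Step 14
Reactants: 26 β-keto tert-butyl ester
Product: 28 CNP0315436.2, via β-keto acid 27 (not isolated)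
Conditions: TFA, CH2Cl2, 0 °C → rt; evaporate; toluene, 60 °C
Reagents that add atoms: none
Why: acidolysis of the tert-butyl ester and decarboxylation of the β-keto acid under base-free conditions, so C13 and the β,γ-unsaturated lactone are not disturbed.

## Compound list

1 | 4,5-dibromofuran-2-carbaldehyde | O=Cc1cc(Br)c(Br)o1 | starting material
2 | 1-(4,5-dibromofuran-2-yl)propan-1-ol (racemic) | CCC(O)c1cc(Br)c(Br)o1 | intermediate
3 | triethyl orthopropionate (1,1,1-triethoxypropane) | CCC(OCC)(OCC)OCC | starting material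
4 | ethyl 2-(4,5-dibromo-2-propylfuran-3-yl)propanoate (racemic) | CCCc1oc(Br)c(Br)c1C(C)C(=O)OCC | intermediate
5 | [3-bromo-4-(1-ethoxy-1-oxopropan-2-yl)-5-propylfuran-2-yl]magnesium chloride | CCCc1oc([Mg]Cl)c(Br)c1C(C)C(=O)OCC | intermediate (not isolated)
6 | methyl 3-bromo-4-(1-ethoxy-1-oxopropan-2-yl)-5-propylfuran-2-carboxylate (racemic) | CCCc1oc(C(=O)OC)c(Br)c1C(C)C(=O)OCC | intermediate
7 | benzyl (2R)-2-[(tert-butoxycarbonyl)amino]-3-iodopropanoate (Boc-3-iodo-L-alanine benzyl ester) | CC(C)(C)OC(=O)N[C@@H](CI)C(=O)OCc1ccccc1 | starting material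
8 | [(2R)-3-(benzyloxy)-2-[(tert-butoxycarbonyl)amino]-3-oxopropyl]zinc iodide | CC(C)(C)OC(=O)N[C@@H](C[Zn]I)C(=O)OCc1ccccc1 | intermediate (not isolated)
9 | benzyl (2S)-2-[(tert-butoxycarbonyl)amino]-3-[4-(1-ethoxy-1-oxopropan-2-yl)-2-(methoxycarbonyl)-5-propylfuran-3-yl]propanoate (C13 epimers) | CCCc1oc(C(=O)OC)c(C[C@@H](C(=O)OCc2ccccc2)NC(=O)OC(C)(C)C)c1C(C)C(=O)OCC | intermediate
10 | (2S)-2-[(tert-butoxycarbonyl)amino]-3-[4-(1-ethoxy-1-oxopropan-2-yl)-2-(methoxycarbonyl)-5-propylfuran-3-yl]propanoic acid (C13 epimers) | CCCc1oc(C(=O)OC)c(C[C@@H](C(=O)O)NC(=O)OC(C)(C)C)c1C(C)C(=O)OCC | intermediate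
11 | S-ethyl (2S)-2-[(tert-butoxycarbonyl)amino]-3-[4-(1-ethoxy-1-oxopropan-2-yl)-2-(methoxycarbonyl)-5-propylfuran-3-yl]propanethioate (C13 epimers) | CCCc1oc(C(=O)OC)c(C[C@@H](C(=O)SCC)NC(=O)OC(C)(C)C)c1C(C)C(=O)OCC | intermediate
12 | methyl (2R)-3-bromo-2-methylpropanoate | BrC[C@H](C)C(=O)OC | starting material
13 | [(2R)-3-methoxy-2-methyl-3-oxopropyl]zinc bromide | Br[Zn]C[C@H](C)C(=O)OC | intermediate (not isolated)
14 | methyl (2S,5S)-5-[(tert-butoxycarbonyl)amino]-6-[4-(1-ethoxy-1-oxopropan-2-yl)-2-(methoxycarbonyl)-5-propylfuran-3-yl]-2-methyl-4-oxohexanoate (C13 epimers) | CCCc1oc(C(=O)OC)c(C[C@@H](C(=O)C[C@H](C)C(=O)OC)NC(=O)OC(C)(C)C)c1C(C)C(=O)OCC | intermediate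
15 | methyl (2S,4S,5S)-5-[(tert-butoxycarbonyl)amino]-6-[4-(1-ethoxy-1-oxopropan-2-yl)-2-(methoxycarbonyl)-5-propylfuran-3-yl]-4-hydroxy-2-methylhexanoate (C13 epimers) | CCCc1oc(C(=O)OC)c(C[C@@H]([C@@H](O)C[C@H](C)C(=O)OC)NC(=O)OC(C)(C)C)c1C(C)C(=O)OCC | intermediate (not isolated)
16 | tert-butyl N-[(1S)-2-[4-(1-ethoxy-1-oxopropan-2-yl)-2-(methoxycarbonyl)-5-propylfuran-3-yl]-1-[(2S,4S)-4-methyl-5-oxooxolan-2-yl]ethyl]carbamate (C13 epimers) | CCCc1oc(C(=O)OC)c(C[C@@H]([C@@H]2C[C@H](C)C(=O)O2)NC(=O)OC(C)(C)C)c1C(C)C(=O)OCC | intermediate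
17 | tert-butyl 5-oxopentanoate | O=CCCCC(=O)OC(C)(C)C | starting material
18 | (1S)-2-[4-(1-ethoxy-1-oxopropan-2-yl)-2-(methoxycarbonyl)-5-propylfuran-3-yl]-1-[(2S,4S)-4-methyl-5-oxooxolan-2-yl]ethan-1-aminium trifluoroacetate (C13 epimers) | CCCc1oc(C(=O)OC)c(C[C@@H]([C@@H]2C[C@H](C)C(=O)O2)[NH3+])c1C(C)C(=O)OCC.[O-]C(=O)C(F)(F)F | intermediate (not isolated)
19 | tert-butyl 5-{[(1S)-2-[4-(1-ethoxy-1-oxopropan-2-yl)-2-(methoxycarbonyl)-5-propylfuran-3-yl]-1-[(2S,4S)-4-methyl-5-oxooxolan-2-yl]ethyl]amino}pentanoate (C13 epimers) | CCCc1oc(C(=O)OC)c(C[C@@H]([C@@H]2C[C@H](C)C(=O)O2)NCCCCC(=O)OC(C)(C)C)c1C(C)C(=O)OCC | intermediate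
20 | ring-opened (Z)-2-ene-1,4-dione of 19 (methyl 2-oxo ester and butanoyl ketone cis on the tetrasubstituted alkene), as ammonium trifluoroacetate | CCCC(=O)/C(C(C)C(=O)OCC)=C(\C(=O)C(=O)OC)C[C@@H]([C@@H]1C[C@H](C)C(=O)O1)[NH2+]CCCCC(=O)OC(C)(C)C.[O-]C(=O)C(F)(F)F | intermediate (not isolated)
21 | 1-pyrrolinium ion: N-(5-tert-butoxy-5-oxopentyl)-5-(methoxycarbonyl)-2-lactonyl-3,4-dihydro-2H-pyrrol-1-ium with a 4-ylidene carrying the butanoyl and propanoate groups, trifluoroacetate | CCCC(=O)/C(C(C)C(=O)OCC)=C1/C[C@@H]([C@@H]2C[C@H](C)C(=O)O2)[N+](CCCCC(=O)OC(C)(C)C)=C1C(=O)OC.[O-]C(=O)C(F)(F)F | intermediate (not isolated)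
22 | methyl (2S,6R,6aR)-1-[5-(tert-butoxy)-5-oxopentyl]-4-(1-ethoxy-1-oxopropan-2-yl)-6-ethyl-2-[(2S,4S)-4-methyl-5-oxooxolan-2-yl]-5-oxo-1,2,3,5,6,6a-hexahydrocyclopenta[b]pyrrole-6a-carboxylate (ethyl trans to N, cis to the ester; C13 epimers) | CC[C@H]1C(=O)C(C(C)C(=O)OCC)=C2C[C@@H]([C@@H]3C[C@H](C)C(=O)O3)N(CCCCC(=O)OC(C)(C)C)[C@@]21C(=O)OC | intermediate
23 | (5R)-5-hydroxy derivative of 22 (allylic alcohol, OH cis to the 6-ethyl group; C13 epimers) | CC[C@H]1[C@@H](O)C(C(C)C(=O)OCC)=C2C[C@@H]([C@@H]3C[C@H](C)C(=O)O3)N(CCCCC(=O)OC(C)(C)C)[C@@]21C(=O)OC | intermediate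
24 | 5-methanesulfonate of 23 | CC[C@H]1[C@@H](OS(C)(=O)=O)C(C(C)C(=O)OCC)=C2C[C@@H]([C@@H]3C[C@H](C)C(=O)O3)N(CCCCC(=O)OC(C)(C)C)[C@@]21C(=O)OC | intermediate (not isolated)
25 | tricyclic lactone diester: C11–C12 fused lactone closed (11S, O trans to ethyl), methyl ester on C9a, N-(4-tert-butoxycarbonylbutyl) chain (C13 epimers) | CC[C@H]1[C@@H]2OC(=O)C(C)C2=C2C[C@@H]([C@@H]3C[C@H](C)C(=O)O3)N(CCCCC(=O)OC(C)(C)C)[C@@]21C(=O)OC | intermediate
26 | tert-butyl ester of the target's 8-carboxylic acid (pentacyclic β-keto ester; C13 R; C8 unassigned) | CC[C@H]1[C@@H]2OC(=O)[C@H](C)C2=C2C[C@@H]([C@@H]3C[C@H](C)C(=O)O3)N3CCCC(C(=O)OC(C)(C)C)C(=O)[C@]213 | intermediate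
27 | 8-carboxylic acid of the target (β-keto acid) | CC[C@H]1[C@@H]2OC(=O)[C@H](C)C2=C2C[C@@H]([C@@H]3C[C@H](C)C(=O)O3)N3CCCC(C(=O)O)C(=O)[C@]213 | intermediate (not isolated)
28 | CNP0315436.2 (3S,9aR,10R,11S,13R,18S,20S in the numbering above) | CC[C@H]1[C@@H]2OC(=O)[C@H](C)C2=C2C[C@@H]([C@@H]3C[C@H](C)C(=O)O3)N3CCCCC(=O)[C@]213 | target

## Summary and risks

Total steps: 14. Longest linear sequence: 14 (1 → 28; compounds 3, 7, 12 and 17 enter as bought building blocks).

Steps most likely to fail:

1. Step 10 (Proposed new method). The freed amine may acylate itself on the keto ester or the lactone instead of condensing, it may condense at the butanoyl ketone, or the new C10–C9a bond may form with poor facial selectivity at the pyrrolinium ion. Fallback with known chemistry, setting out from 16 and returning at 22: mCPBA opens the furan of the carbamate, whose N–H closes onto the keto-ester carbonyl to give the N-Boc cyclic hemiaminal F1. BF3·OEt2 (CH2Cl2, −40 → 0 °C) ionises it to the N-acyliminium ion, which is trapped by the enol of the butanoyl ketone (acyliminium π-cyclisation, an intramolecular Mannich reaction) to give the N-Boc bicyclic enone F2. TFA gives the secondary amine F3, and reductive amination with 17 (NaBH(OAc)3) gives 22.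

2. Step 13. The hindered C9a ester may be attacked too slowly, so that the lactone enolates that must be formed first condense with other molecules, or the C13 dienolate is protonated at C1 or from the wrong face. Fallback setting out from 23 and returning at 28, which closes the azepanone before the fused lactone exists and sets C13 in a separate last operation: TBSOTf/2,6-lutidine gives the silyl ether F4; KOt-Bu (THF, 0 °C) effects the Dieckmann closure to the β-keto ester F5. TFA (CH2Cl2, then 40 °C) removes the silyl and tert-butyl groups, decarboxylates and ionises the allylic C11–O bond, so that the ester carbonyl closes the lactone anti to the ethyl group, giving the C13 epimer mixture of the target F6. LiHMDS (−78 °C) and an inverse AcOH quench then set C13 and give 28.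

3. Step 12. The hydroxy ester may lactonise by acyl transfer with retention before it is activated, or the allylic mesylate may eliminate to a cyclopentadiene or fragment through the β-amino group. Fallback setting out from 22 and returning at 25, which never places a leaving group on C11: (R)-Me-CBS/catecholborane (toluene, −78 °C) delivers hydride to the ethyl-bearing face under catalyst control to give the (5S)-alcohol F7 (OH trans to ethyl), which lactonises by ordinary acyl transfer with retention (PPTS, toluene, 50 °C) to 25.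

## Further compounds

F1 | step 10 | methyl 1-(tert-butoxycarbonyl)-2-hydroxy-5-lactonyl-3-ylidene-pyrrolidine-2-carboxylate (N-Boc cyclic hemiaminal of the ring-opened enedione) | CCCC(=O)/C(C(C)C(=O)OCC)=C1/C[C@@H]([C@@H]2C[C@H](C)C(=O)O2)N(C(=O)OC(C)(C)C)C1(O)C(=O)OC
F2 | step 10 | N-Boc analogue of 22 (1-tert-butoxycarbonyl in place of the pentanoate chain) | CC[C@H]1C(=O)C(C(C)C(=O)OCC)=C2C[C@@H]([C@@H]3C[C@H](C)C(=O)O3)N(C(=O)OC(C)(C)C)[C@@]21C(=O)OC
F3 | step 10 | N-unsubstituted analogue of 22 (secondary amine) | CC[C@H]1C(=O)C(C(C)C(=O)OCC)=C2C[C@@H]([C@@H]3C[C@H](C)C(=O)O3)N[C@@]21C(=O)OC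
F4 | step 13 | tert-butyldimethylsilyl ether of 23 | CC[C@H]1[C@@H](O[Si](C)(C)C(C)(C)C)C(C(C)C(=O)OCC)=C2C[C@@H]([C@@H]3C[C@H](C)C(=O)O3)N(CCCCC(=O)OC(C)(C)C)[C@@]21C(=O)OC
F5 | step 13 | tricyclic azepanone β-keto tert-butyl ester with the C11 silyl ether and the open C13 ethyl ester | CC[C@H]1[C@@H](O[Si](C)(C)C(C)(C)C)C(C(C)C(=O)OCC)=C2C[C@@H]([C@@H]3C[C@H](C)C(=O)O3)N3CCCC(C(=O)OC(C)(C)C)C(=O)[C@]213
F6 | step 13 | target as a mixture of C13 epimers | CC[C@H]1[C@@H]2OC(=O)C(C)C2=C2C[C@@H]([C@@H]3C[C@H](C)C(=O)O3)N3CCCCC(=O)[C@]213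
F7 | step 12 | (5S)-epimer of 23 (allylic alcohol, OH trans to the 6-ethyl group) | CC[C@H]1[C@H](O)C(C(C)C(=O)OCC)=C2C[C@@H]([C@@H]3C[C@H](C)C(=O)O3)N(CCCCC(=O)OC(C)(C)C)[C@@]21C(=O)OC
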